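**Retrosynthetic overview**
1. Numbering: ring C1 (CH–O-acyl), C2 (C=O), C3 (C–CH3, oxirane), C4 (CH, oxirane), C5 (CH2), C6 (CH); side chain C7(=C14H2)–C8H(O-acyl)–C9H2–C10H=C11(CH3)2. Target 24 ⇐ diol 21 (both angelates put on last) ⇐ silyl ether 20.
2. Key disconnection C1–C6: 20 ⇐ open-chain epoxy α-keto aldehyde 19 by an intramolecular carbonyl-ene cyclisation. The enabling feature is the homoallylic-alcohol array C1(O)–C6–C7(=C14H2) of the cyclohexanone ring next to the C2 ketone: C1 can be the aldehyde carbon of a chelating 1,2-dicarbonyl enophile, C6=C7–C14H3 the ene, and the cis-fused C3–C4 oxirane the turn that holds C2 and C5 syn.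
3. 19 ⇐ epoxy alcohol 15 (C1 added as a hydroxymethyl anion equivalent, then double oxidation) ⇐ (2Z,5Z)-dienol 14 by Sharpless epoxidation (sets C3, C4).
4. 14 ⇐ aldehyde 10 by Still–Gennari olefination (C3=C4) ⇐ methyl ketone 6 by a Z-selective Wittig reaction (C6=C7) ⇐ methyl (S)-glycidate 1 + alkenyl Grignard reagent 2 (C8 from the chiral pool).
5. Ring order: oxirane first, on the open chain (step 8); six-membered carbocycle second (step 13).

Key step: step 13

Remark: both ester groups are read as angelates ((Z)-2-methylbut-2-enoates), all five stereocentres are S, and 1, 2, 7, 11 and 22 are taken to be commercially available.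

Step 1
Reactants: 1 methyl (2S)-oxirane-2-carboxylate (methyl (S)-glycidate); 2 (2-methylprop-1-en-1-yl)magnesium bromide
Product: 3 methyl (2S)-2-hydroxy-5-methylhex-4-enoate
Conditions: 2 (1.3 equiv), CuI (10 mol%), THF, −40 → −20 °C; aq. NH4Cl
Reagents that add atoms: none
Why: Copper-catalysed SN2 opening of the unsubstituted oxirane carbon by the alkenyl Grignard reagent (organocuprate epoxide opening) should outrun ester addition at this temperature and leaves the stereocentre, the future C8 (S), untouched.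

Step 2
Reactants: 3 methyl (2S)-2-hydroxy-5-methylhex-4-enoate
Product: 4 methyl (2S)-2-[(tert-butyldimethylsilyl)oxy]-5-methylhex-4-enoate
Conditions: TBSCl (1.2 equiv), imidazole (2.5 equiv), DMF, 0 °C → rt
Reagents that add atoms: tert-butyldimethylsilyl chloride, CC(C)(C)[Si](C)(C)Cl
Why: Imidazole-promoted silylation of a secondary alcohol, with no bond to the stereocentre broken.

Step 3
Reactants: 4 methyl (2S)-2-[(tert-butyldimethylsilyl)oxy]-5-methylhex-4-enoate
Product: 6 (3S)-3-[(tert-butyldimethylsilyl)oxy]-6-methylhept-5-en-2-one, via Weinreb amide 5 (not isolated)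
Conditions: MeNH(OMe)·HCl (1.5 equiv), iPrMgCl (3.0 equiv), THF, −20 °C; then MeMgBr (2.5 equiv), −20 → 0 °C; aq. NH4Cl
Reagents that add atoms: N,O-dimethylhydroxylamine hydrochloride, CNOC.Cl (its atoms are carried by 5 only); methylmagnesium bromide, C[Mg]Br
Why: One-flask Weinreb ketone synthesis, in which the magnesium amide turns the ester into the N-methoxy-N-methylamide and the chelated adduct with MeMgBr stops at the ketone; the low temperature should protect the α-silyloxy stereocentre.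

Step 4
Reactants: 6 (3S)-3-[(tert-butyldimethylsilyl)oxy]-6-methylhept-5-en-2-one; 7 [2-(1,3-dioxolan-2-yl)ethyl]triphenylphosphonium bromide
Product: 9 2-[(2Z,4S)-4-[(tert-butyldimethylsilyl)oxy]-3,7-dimethylocta-2,6-dien-1-yl]-1,3-dioxolane, via phosphonium ylide 8 (not isolated)
Conditions: 7 (1.5 equiv), KN(SiMe3)2 (1.45 equiv), THF, 0 °C; then 6, −78 °C → rt
Reagents that add atoms: none
Why: Wittig olefination of an α-alkoxy methyl ketone with a non-stabilised ylide under lithium-free conditions is Z-selective for trisubstituted alkenes, placing the ylide chain (C5) cis to the oxygen-bearing C8; C8 itself is not touched.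

Step 5
Reactants: 9 2-[(2Z,4S)-4-[(tert-butyldimethylsilyl)oxy]-3,7-dimethylocta-2,6-dien-1-yl]-1,3-dioxolane
Product: 10 (3Z,5S)-5-[(tert-butyldimethylsilyl)oxy]-4,8-dimethylnona-3,7-dienal
Conditions: pyridinium p-toluenesulfonate (0.2 equiv), acetone/H2O (9:1), 50 °C
Reagents that add atoms: water, O
Why: Mildly acidic acetal hydrolysis should free the β,γ-unsaturated aldehyde without moving the alkene into conjugation or cleaving the hindered secondary silyl ether.

Step 6
Reactants: 10 (3Z,5S)-5-[(tert-butyldimethylsilyl)oxy]-4,8-dimethylnona-3,7-dienal; 11 ethyl 2-[bis(2,2,2-trifluoroethoxy)phosphoryl]propanoate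
Product: 13 ethyl (2Z,5Z,7S)-7-[(tert-butyldimethylsilyl)oxy]-2,6,10-trimethylundeca-2,5,9-trienoate, via potassium phosphonate carbanion 12 (not isolated)
Conditions: 11 (1.3 equiv), KN(SiMe3)2 (1.25 equiv), 18-crown-6 (3 equiv), THF, −78 °C; then 10, −78 °C
Reagents that add atoms: none
Why: Still–Gennari variant of the Horner–Wadsworth–Emmons reaction (kinetic control with the trifluoroethyl phosphonate and a dissociated potassium ion) should give the (Z)-2-methyl enoate, with C2 cis to C5; the weakly basic anion should not enolise the aldehyde.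

Step 7
Reactants: 13 ethyl (2Z,5Z,7S)-7-[(tert-butyldimethylsilyl)oxy]-2,6,10-trimethylundeca-2,5,9-trienoate
Product: 14 (2Z,5Z,7S)-7-[(tert-butyldimethylsilyl)oxy]-2,6,10-trimethylundeca-2,5,9-trien-1-ol
Conditions: iBu2AlH (2.5 equiv), CH2Cl2, −78 → −20 °C; aq. potassium sodium tartrate
Reagents that add atoms: none
Why: 1,2-Reduction of the enoate by the aluminium hydride gives the allylic alcohol with both alkene geometries retained.

Step 8
Reactants: 14 (2Z,5Z,7S)-7-[(tert-butyldimethylsilyl)oxy]-2,6,10-trimethylundeca-2,5,9-trien-1-ol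
Product: 15 [(2R,3S)-3-[(2Z,4S)-4-[(tert-butyldimethylsilyl)oxy]-3,7-dimethylocta-2,6-dien-1-yl]-2-methyloxiran-2-yl]methanol
Conditions: Ti(OiPr)4 (0.5 equiv), D-(−)-diethyl tartrate (0.6 equiv), tBuOOH (2 equiv, isooctane), 4 Å molecular sieves, CH2Cl2, −20 °C
Reagents that add atoms: tert-butyl hydroperoxide, CC(C)(C)OO
Why: Katsuki–Sharpless asymmetric epoxidation: the titanium tartrate binds the allylic hydroxyl, so only C3=C4 is epoxidised (syn addition keeps C2 and C5 cis), and since L-(+)-tartrate turns (Z)-allylic alcohols such as nerol into (2S,3R)-epoxy alcohols, the D-(−)-ester should give the (2R,3S)-epoxide under reagent control, the remote C8 centre having little say.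

Step 9
Reactants: 15 [(2R,3S)-3-[(2Z,4S)-4-[(tert-butyldimethylsilyl)oxy]-3,7-dimethylocta-2,6-dien-1-yl]-2-methyloxiran-2-yl]methanol
Product: 16 (2S,3S)-3-[(2Z,4S)-4-[(tert-butyldimethylsilyl)oxy]-3,7-dimethylocta-2,6-dien-1-yl]-2-methyloxirane-2-carbaldehyde
Conditions: Dess–Martin periodinane (1.3 equiv), NaHCO3, CH2Cl2, 0 °C → rt
Reagents that add atoms: none
Why: Dess–Martin oxidation under buffered conditions gives the epoxy aldehyde, whose quaternary α-carbon cannot epimerise (the descriptor changes only through CIP priorities).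

Step 10
Reactants: 16 (2S,3S)-3-[(2Z,4S)-4-[(tert-butyldimethylsilyl)oxy]-3,7-dimethylocta-2,6-dien-1-yl]-2-methyloxirane-2-carbaldehyde
Product: 17 1-[(2R,3S)-3-[(2Z,4S)-4-[(tert-butyldimethylsilyl)oxy]-3,7-dimethylocta-2,6-dien-1-yl]-2-methyloxiran-2-yl]-2-[dimethyl(propan-2-yloxy)silyl]ethan-1-ol (both carbinol epimers)
Conditions: (iPrO)Me2SiCH2MgCl (2 equiv), THF, −78 → −40 °C; aq. NH4Cl
Reagents that add atoms: {[dimethyl(propan-2-yloxy)silyl]methyl}magnesium chloride, CC(C)O[Si](C)(C)C[Mg]Cl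
Why: Grignard addition of a silylmethyl hydroxymethyl-anion equivalent to the aldehyde brings in C1; the new carbinol centre (C2) needs no control because step 12 oxidises it to the ketone.

Step 11
Reactants: 17 1-[(2R,3S)-3-[(2Z,4S)-4-[(tert-butyldimethylsilyl)oxy]-3,7-dimethylocta-2,6-dien-1-yl]-2-methyloxiran-2-yl]-2-[dimethyl(propan-2-yloxy)silyl]ethan-1-ol
Product: 18 1-[(2R,3S)-3-[(2Z,4S)-4-[(tert-butyldimethylsilyl)oxy]-3,7-dimethylocta-2,6-dien-1-yl]-2-methyloxiran-2-yl]ethane-1,2-diol (both carbinol epimers)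
Conditions: 30% aq. H2O2, KF, KHCO3, THF/MeOH (1:1), rt
Reagents that add atoms: hydrogen peroxide, OO
Why: Tamao–Fleming oxidation replaces the alkoxysilyl group by hydroxyl under weakly basic conditions that should leave the alkenes, the oxirane and the TBS ether alone.

Step 12
Reactants: 18 1-[(2R,3S)-3-[(2Z,4S)-4-[(tert-butyldimethylsilyl)oxy]-3,7-dimethylocta-2,6-dien-1-yl]-2-methyloxiran-2-yl]ethane-1,2-diol
Product: 19 2-[(2S,3S)-3-[(2Z,4S)-4-[(tert-butyldimethylsilyl)oxy]-3,7-dimethylocta-2,6-dien-1-yl]-2-methyloxiran-2-yl]-2-oxoacetaldehyde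
Conditions: (COCl)2 (3 equiv), DMSO (6 equiv), CH2Cl2, −78 °C; Et3N (10 equiv), −78 → −20 °C; pentane, filtration, evaporation; used at once
Reagents that add atoms: none
Why: Swern oxidation of both hydroxyls of the 1,2-diol, which does not cleave the C1–C2 bond, should give the α-keto aldehyde; it has no enolisable hydrogen (C3 is quaternary), so the amine base is tolerated and both C2 epimers converge.

Step 13
Reactants: 19 2-[(2S,3S)-3-[(2Z,4S)-4-[(tert-butyldimethylsilyl)oxy]-3,7-dimethylocta-2,6-dien-1-yl]-2-methyloxiran-2-yl]-2-oxoacetaldehyde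
Product: 20 (1S,3S,4S,6S)-4-[(3S)-3-[(tert-butyldimethylsilyl)oxy]-6-methylhepta-1,5-dien-2-yl]-3-hydroxy-1-methyl-7-oxabicyclo[4.1.0]heptan-2-one
Conditions: [Cu((S,S)-tBu-box)](SbF6)2 (10 mol%; ligand = 2,2′-(propane-2,2-diyl)bis[(4S)-4-tert-butyl-4,5-dihydro-1,3-oxazole]), 4 Å molecular sieves, CH2Cl2 (0.01 M), −40 → 0 °C
Reagents that add atoms: none
Why: The divalent-copper bis(oxazoline) Lewis acid should chelate the s-cis 1,2-dicarbonyl of 19 through the aldehyde and ketone oxygens, and the activated aldehyde carbon C1 is then attacked by C6 of the (Z)-C6=C7 alkene while the aldehyde oxygen accepts a hydrogen from the C14 methyl group (concerted, asynchronous carbonyl-ene reaction, type 1 intramolecular mode); the closest known reactions are the Lewis-acid cyclisation of citronellal to isopulegol and the copper bis(oxazoline)-catalysed ene reactions of glyoxylates and of tethered α-keto esters. The cyclohexanone ring closes in a 6-exo-trig sense with respect to both the C1=O and the C6=C7 π bonds, through a chair-like transition state in which the cis-oxirane holds C2 and C5 syn. C1 is set by the catalyst: by analogy with glyoxylate, the (S,S)-tert-butyl ligand should leave the Si face of the chelated aldehyde open, which gives (1S). C6 is set relative to C1 by the chair, in which the chelated C1–O bond and the C7 substituent are both equatorial (trans, as in isopulegol), which gives (6S). The step needs aldehyde-over-ketone and C6=C7-over-C10=C11 chemoselectivity (secured by the more electrophilic aldehyde and by six- against five- or ten-membered closure), hydrogen transfer from C14 and not from C8–H (secured by the (Z)-geometry, which puts the methyl group trans to the tether and next to the equatorial oxygen), and facial control against the resident oxirane and C8 centres (expected to be dominated by the catalyst, both being remote from C1).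

Step 14
Reactants: 20 (1S,3S,4S,6S)-4-[(3S)-3-[(tert-butyldimethylsilyl)oxy]-6-methylhepta-1,5-dien-2-yl]-3-hydroxy-1-methyl-7-oxabicyclo[4.1.0]heptan-2-one
Product: 21 (1S,3S,4S,6S)-3-hydroxy-4-[(3S)-3-hydroxy-6-methylhepta-1,5-dien-2-yl]-1-methyl-7-oxabicyclo[4.1.0]heptan-2-one
Conditions: HF·pyridine, pyridine, THF, 0 °C → rt
Reagents that add atoms: none
Why: Fluoride-induced desilylation under pyridine-buffered conditions should remove the secondary TBS ether without opening the epoxy ketone or disturbing the α-ketol.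

Step 15
Reactants: 21 (1S,3S,4S,6S)-3-hydroxy-4-[(3S)-3-hydroxy-6-methylhepta-1,5-dien-2-yl]-1-methyl-7-oxabicyclo[4.1.0]heptan-2-one; 22 (2Z)-2-methylbut-2-enoic acid (angelic acid)
Product: 24 (1S,3S,4S,6S)-1-methyl-4-[(3S)-6-methyl-3-{[(2Z)-2-methylbut-2-enoyl]oxy}hepta-1,5-dien-2-yl]-2-oxo-7-oxabicyclo[4.1.0]heptan-3-yl (2Z)-2-methylbut-2-enoate (CNP0271744.2), via mixed anhydride 23 (not isolated)
Conditions: 22 (4 equiv), 2,4,6-trichlorobenzoyl chloride (4 equiv), Et3N (4.2 equiv), toluene, rt; then 21, toluene, 75 °C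
Reagents that add atoms: 2,4,6-trichlorobenzoyl chloride, O=C(Cl)c1c(Cl)cc(Cl)cc1Cl (its aroyl group is carried by 23 only)
Why: Yamaguchi-type acylation through the mixed trichlorobenzoic anhydride, run without a nucleophilic catalyst, is the stereoconservative way to make angelates and should esterify both secondary hydroxyls without Z→E isomerisation to tiglate; no stereocentre is altered.

**Compound list**
1 | methyl (2S)-oxirane-2-carboxylate | COC(=O)[C@@H]1CO1 | starting material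
2 | (2-methylprop-1-en-1-yl)magnesium bromide | CC(C)=C[Mg]Br | starting material
3 | methyl (2S)-2-hydroxy-5-methylhex-4-enoate | COC(=O)[C@@H](O)CC=C(C)C | intermediate
4 | methyl (2S)-2-[(tert-butyldimethylsilyl)oxy]-5-methylhex-4-enoate | COC(=O)[C@H](CC=C(C)C)O[Si](C)(C)C(C)(C)C | intermediate
5 | (2S)-2-[(tert-butyldimethylsilyl)oxy]-N-methoxy-N,5-dimethylhex-4-enamide | CON(C)C(=O)[C@H](CC=C(C)C)O[Si](C)(C)C(C)(C)C | intermediate (not isolated)
6 | (3S)-3-[(tert-butyldimethylsilyl)oxy]-6-methylhept-5-en-2-one | CC(=O)[C@H](CC=C(C)C)O[Si](C)(C)C(C)(C)C | intermediate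
7 | [2-(1,3-dioxolan-2-yl)ethyl]triphenylphosphonium bromide | [Br-].C1COC(CC[P+](c2ccccc2)(c2ccccc2)c2ccccc2)O1 | starting material
8 | [2-(1,3-dioxolan-2-yl)ethylidene]triphenylphosphorane | C1COC(CC=P(c2ccccc2)(c2ccccc2)c2ccccc2)O1 | intermediate (not isolated)
9 | 2-[(2Z,4S)-4-[(tert-butyldimethylsilyl)oxy]-3,7-dimethylocta-2,6-dien-1-yl]-1,3-dioxolane | O1CCOC1C/C=C(C)\[C@H](CC=C(C)C)O[Si](C)(C)C(C)(C)C | intermediate
10 | (3Z,5S)-5-[(tert-butyldimethylsilyl)oxy]-4,8-dimethylnona-3,7-dienal | O=CC/C=C(C)\[C@H](CC=C(C)C)O[Si](C)(C)C(C)(C)C | intermediate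
11 | ethyl 2-[bis(2,2,2-trifluoroethoxy)phosphoryl]propanoate | CCOC(=O)C(C)P(=O)(OCC(F)(F)F)OCC(F)(F)F | starting material
12 | potassium salt of the α-carbanion of 11 | [K+].CCOC(=O)[C-](C)P(=O)(OCC(F)(F)F)OCC(F)(F)F | intermediate (not isolated)
13 | ethyl (2Z,5Z,7S)-7-[(tert-butyldimethylsilyl)oxy]-2,6,10-trimethylundeca-2,5,9-trienoate | CCOC(=O)/C(C)=C\C/C=C(C)\[C@H](CC=C(C)C)O[Si](C)(C)C(C)(C)C | intermediate
14 | (2Z,5Z,7S)-7-[(tert-butyldimethylsilyl)oxy]-2,6,10-trimethylundeca-2,5,9-trien-1-ol | OC/C(C)=C\C/C=C(C)\[C@H](CC=C(C)C)O[Si](C)(C)C(C)(C)C | intermediate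
15 | [(2R,3S)-3-[(2Z,4S)-4-[(tert-butyldimethylsilyl)oxy]-3,7-dimethylocta-2,6-dien-1-yl]-2-methyloxiran-2-yl]methanol | OC[C@@]1(C)O[C@H]1C/C=C(C)\[C@H](CC=C(C)C)O[Si](C)(C)C(C)(C)C | intermediate
16 | (2S,3S)-3-[(2Z,4S)-4-[(tert-butyldimethylsilyl)oxy]-3,7-dimethylocta-2,6-dien-1-yl]-2-methyloxirane-2-carbaldehyde | O=C[C@@]1(C)O[C@H]1C/C=C(C)\[C@H](CC=C(C)C)O[Si](C)(C)C(C)(C)C | intermediate
17 | 1-[(2R,3S)-3-[(2Z,4S)-4-[(tert-butyldimethylsilyl)oxy]-3,7-dimethylocta-2,6-dien-1-yl]-2-methyloxiran-2-yl]-2-[dimethyl(propan-2-yloxy)silyl]ethan-1-ol (carbinol epimers) | CC(C)O[Si](C)(C)CC(O)[C@@]1(C)O[C@H]1C/C=C(C)\[C@H](CC=C(C)C)O[Si](C)(C)C(C)(C)C | intermediate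
18 | 1-[(2R,3S)-3-[(2Z,4S)-4-[(tert-butyldimethylsilyl)oxy]-3,7-dimethylocta-2,6-dien-1-yl]-2-methyloxiran-2-yl]ethane-1,2-diol (carbinol epimers) | OCC(O)[C@@]1(C)O[C@H]1C/C=C(C)\[C@H](CC=C(C)C)O[Si](C)(C)C(C)(C)C | intermediate
19 | 2-[(2S,3S)-3-[(2Z,4S)-4-[(tert-butyldimethylsilyl)oxy]-3,7-dimethylocta-2,6-dien-1-yl]-2-methyloxiran-2-yl]-2-oxoacetaldehyde | O=CC(=O)[C@@]1(C)O[C@H]1C/C=C(C)\[C@H](CC=C(C)C)O[Si](C)(C)C(C)(C)C | intermediate
20 | (1S,3S,4S,6S)-4-[(3S)-3-[(tert-butyldimethylsilyl)oxy]-6-methylhepta-1,5-dien-2-yl]-3-hydroxy-1-methyl-7-oxabicyclo[4.1.0]heptan-2-one | C=C([C@H](CC=C(C)C)O[Si](C)(C)C(C)(C)C)[C@@H]1C[C@@H]2O[C@]2(C)C(=O)[C@H]1O | intermediate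
21 | (1S,3S,4S,6S)-3-hydroxy-4-[(3S)-3-hydroxy-6-methylhepta-1,5-dien-2-yl]-1-methyl-7-oxabicyclo[4.1.0]heptan-2-one | C=C([C@H](CC=C(C)C)O)[C@@H]1C[C@@H]2O[C@]2(C)C(=O)[C@H]1O | intermediate
22 | (2Z)-2-methylbut-2-enoic acid (angelic acid) | C/C=C(C)\C(=O)O | starting material
23 | (2Z)-2-methylbut-2-enoic 2,4,6-trichlorobenzoic anhydride | C/C=C(C)\C(=O)OC(=O)c1c(Cl)cc(Cl)cc1Cl | intermediate (not isolated)
24 | (1S,3S,4S,6S)-1-methyl-4-[(3S)-6-methyl-3-{[(2Z)-2-methylbut-2-enoyl]oxy}hepta-1,5-dien-2-yl]-2-oxo-7-oxabicyclo[4.1.0]heptan-3-yl (2Z)-2-methylbut-2-enoate | C=C([C@H](CC=C(C)C)OC(=O)/C(C)=C\C)[C@@H]1C[C@@H]2O[C@]2(C)C(=O)[C@H]1OC(=O)/C(C)=C\C | target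

**Step count and risks**
Total: 15 steps. Longest linear sequence: 15 steps (from 1).

Most likely to fail:

Step 13. The facial selectivity may be poor or reversed if the chiral catalyst and the two resident stereo-elements (oxirane, C8) pull in different directions, and the strong Lewis acid may open or rearrange the epoxy ketone. The fallback makes the ring before the oxirane, so the ene step meets no epoxide and the oxirane is then placed by substrate direction. It sets out from 14 and comes back to the route at 24. Allylic oxidation of 14 with MnO2 should give the (2Z,5Z)-trienal F1. Addition of (iPrO)Me2SiCH2MgCl gives the β-hydroxysilane F2, and Tamao–Fleming oxidation gives the allylic 1,2-diol F3. Swern oxidation gives the dienyl α-keto aldehyde F4, and the same copper-catalysed ene cyclisation, now opposed only by C8, gives the 6-hydroxy-cyclohexenone F5. HF·pyridine gives the diol F6, and mixed-anhydride angeloylation as in step 15 gives the bis-angelate enone F7. Luche reduction (NaBH4, CeCl3·7H2O, MeOH, −78 °C; axial hydride delivery, as for carvone) gives the allylic alcohol F8 with C2–OH cis to the C6 side chain. Hydroxyl-directed epoxidation (VO(acac)2, tBuOOH) then places the oxirane syn to that hydroxyl, that is cis to the side chain, in the epoxy alcohol F9. Dess–Martin oxidation of F9 gives 24.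

Step 12. The second oxidation may stall, the diol may cleave, or the very electrophilic keto aldehyde may be trapped as hydrate or oligomer, so that no free monomer reaches step 13. The fallback brings C1 in at the aldehyde oxidation level as a masked formyl anion; it sets out from 16 and comes back at 19. 2-Lithio-1,3-dithiane (THF, −78 °C) adds to 16 to give the dithianyl carbinol F10. Parikh–Doering oxidation (SO3·pyridine, DMSO, iPr2NEt) gives the 2-acyl-1,3-dithiane F11. Alkylative hydrolysis (MeI, CaCO3, MeCN/H2O) then unmasks the aldehyde to give 19, which is dried over 4 Å molecular sieves before step 13.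

Step 15. The angeloyl group may isomerise to tigloyl during activation, the hindered α-ketol hydroxyl may acylate incompletely, or C1 may epimerise on long heating with amine salts. The fallback builds the (Z)-alkenes of the esters in place; it sets out from 21 and comes back at 24. Carbodiimide esterification (DCC, catalytic DMAP, CH2Cl2, 0 °C) of both hydroxyls with 2-[bis(2,2,2-trifluoroethoxy)phosphoryl]propanoic acid gives the bis(phosphonopropanoate) F12. Double Still–Gennari olefination with acetaldehyde (KN(SiMe3)2, 18-crown-6, THF, −78 °C) then gives both (Z)-2-methylbut-2-enoates, that is 24.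

**Further compounds**
F1 | step 13 | (2Z,5Z,7S)-7-[(tert-butyldimethylsilyl)oxy]-2,6,10-trimethylundeca-2,5,9-trienal | O=C/C(C)=C\C/C=C(C)\[C@H](CC=C(C)C)O[Si](C)(C)C(C)(C)C
F2 | step 13 | (3Z,6Z,8S)-8-[(tert-butyldimethylsilyl)oxy]-1-[dimethyl(propan-2-yloxy)silyl]-3,7,11-trimethyldodeca-3,6,10-trien-2-ol | CC(C)O[Si](C)(C)CC(O)/C(C)=C\C/C=C(C)\[C@H](CC=C(C)C)O[Si](C)(C)C(C)(C)C
F3 | step 13 | (3Z,6Z,8S)-8-[(tert-butyldimethylsilyl)oxy]-3,7,11-trimethyldodeca-3,6,10-triene-1,2-diol | OCC(O)/C(C)=C\C/C=C(C)\[C@H](CC=C(C)C)O[Si](C)(C)C(C)(C)C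
F4 | step 13 | (3Z,6Z,8S)-8-[(tert-butyldimethylsilyl)oxy]-3,7,11-trimethyl-2-oxododeca-3,6,10-trienal | O=CC(=O)/C(C)=C\C/C=C(C)\[C@H](CC=C(C)C)O[Si](C)(C)C(C)(C)C
F5 | step 13 | (5S,6S)-5-[(3S)-3-[(tert-butyldimethylsilyl)oxy]-6-methylhepta-1,5-dien-2-yl]-6-hydroxy-2-methylcyclohex-2-en-1-one | C=C([C@H](CC=C(C)C)O[Si](C)(C)C(C)(C)C)[C@@H]1CC=C(C)C(=O)[C@H]1O
F6 | step 13 | (5S,6S)-6-hydroxy-5-[(3S)-3-hydroxy-6-methylhepta-1,5-dien-2-yl]-2-methylcyclohex-2-en-1-one | C=C([C@H](CC=C(C)C)O)[C@@H]1CC=C(C)C(=O)[C@H]1O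
F7 | step 13 | (1S,6S)-3-methyl-6-[(3S)-6-methyl-3-{[(2Z)-2-methylbut-2-enoyl]oxy}hepta-1,5-dien-2-yl]-2-oxocyclohex-3-en-1-yl (2Z)-2-methylbut-2-enoate | C=C([C@H](CC=C(C)C)OC(=O)/C(C)=C\C)[C@@H]1CC=C(C)C(=O)[C@H]1OC(=O)/C(C)=C\C
F8 | step 13 | (1S,2S,6S)-2-hydroxy-3-methyl-6-[(3S)-6-methyl-3-{[(2Z)-2-methylbut-2-enoyl]oxy}hepta-1,5-dien-2-yl]cyclohex-3-en-1-yl (2Z)-2-methylbut-2-enoate | C=C([C@H](CC=C(C)C)OC(=O)/C(C)=C\C)[C@@H]1CC=C(C)[C@H](O)[C@H]1OC(=O)/C(C)=C\C
F9 | step 13 | (1R,2R,3S,4S,6S)-2-hydroxy-1-methyl-4-[(3S)-6-methyl-3-{[(2Z)-2-methylbut-2-enoyl]oxy}hepta-1,5-dien-2-yl]-7-oxabicyclo[4.1.0]heptan-3-yl (2Z)-2-methylbut-2-enoate | C=C([C@H](CC=C(C)C)OC(=O)/C(C)=C\C)[C@@H]1C[C@@H]2O[C@]2(C)[C@H](O)[C@H]1OC(=O)/C(C)=C\C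
F10 | step 12 | (1,3-dithian-2-yl)[(2R,3S)-3-[(2Z,4S)-4-[(tert-butyldimethylsilyl)oxy]-3,7-dimethylocta-2,6-dien-1-yl]-2-methyloxiran-2-yl]methanol (carbinol epimers) | OC(C1SCCCS1)[C@@]1(C)O[C@H]1C/C=C(C)\[C@H](CC=C(C)C)O[Si](C)(C)C(C)(C)C
F11 | step 12 | (1,3-dithian-2-yl)[(2S,3S)-3-[(2Z,4S)-4-[(tert-butyldimethylsilyl)oxy]-3,7-dimethylocta-2,6-dien-1-yl]-2-methyloxiran-2-yl]methanone | O=C(C1SCCCS1)[C@@]1(C)O[C@H]1C/C=C(C)\[C@H](CC=C(C)C)O[Si](C)(C)C(C)(C)C
F12 | step 15 | (1S,3S,4S,6S)-4-[(3S)-3-({2-[bis(2,2,2-trifluoroethoxy)phosphoryl]propanoyl}oxy)-6-methylhepta-1,5-dien-2-yl]-1-methyl-2-oxo-7-oxabicyclo[4.1.0]heptan-3-yl 2-[bis(2,2,2-trifluoroethoxy)phosphoryl]propanoate (epimers at the phosphorus-bearing carbons) | C=C([C@H](CC=C(C)C)OC(=O)C(C)P(=O)(OCC(F)(F)F)OCC(F)(F)F)[C@@H]1C[C@@H]2O[C@]2(C)C(=O)[C@H]1OC(=O)C(C)P(=O)(OCC(F)(F)F)OCC(F)(F)F
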